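**Retrosynthetic overview**
- Diacarperoxide C ⇒ RuO4 cleavage of the tetrasubstituted cyclohexene of a cyclohexenylethyl 1,2-dioxane ester; this biogenetic ring-opening is done last.
- C6 quaternary centre ⇒ axial methyl transfer from AlMe3 to a cyclic peroxycarbenium ion made from a 6-methoxy-1,2-dioxane, so that C3 dictates C6.
- 1,2-Dioxane (the only ring that is formed) ⇒ catalyst-controlled 6-exo peroxy-Michael addition of a ketone-derived hydroperoxy ketal to the (E)-2-methyl enoate, the biogenetic hydroperoxide-to-enoate closure; it sets C3 and C2.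
- Hydroperoxy ketal ⇒ keto enoate ⇒ kinetic enolate of dihydro-β-ionone plus methyl γ-bromotiglate.
- Ring order: the cyclohexene comes with dihydro-β-ionone, the 1,2-dioxane is closed in step 3, the carbocycle is opened in step 5.

Assumption: the presumed biosynthesis is taken as conjugate addition of a C6 hydroperoxide to the C2=C3 enoate followed by oxidative opening of the C9=C14 bond, and dihydro-β-ionone 1 and methyl (2E)-4-bromo-2-methylbut-2-enoate 2 are taken as catalogue chemicals.

**Route**

Step 1
Reactants: 1 dihydro-β-ionone [4-(2,6,6-trimethylcyclohex-1-en-1-yl)butan-2-one]; 2 methyl (2E)-4-bromo-2-methylbut-2-enoate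
Product: 4 methyl (2E)-2-methyl-6-oxo-8-(2,6,6-trimethylcyclohex-1-en-1-yl)oct-2-enoate, via kinetic lithium enolate 3 (not isolated)
Conditions: LiN(iPr)2 (1.05 equiv), THF, −78 °C, 30 min; then 2, DMPU, −78 → −40 °C
Reagents that add atoms: none
Why: Kinetic deprotonation of the methyl ketone at CH3 and SN2 enolate alkylation by the primary allylic bromide, whose α-methyl group slows the competing Michael-initiated ring closure; no stereocentre is formed and the E geometry of 2 is carried over.

Step 2
Reactants: 4 methyl (2E)-2-methyl-6-oxo-8-(2,6,6-trimethylcyclohex-1-en-1-yl)oct-2-enoate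
Product: 5 methyl (2E)-6-hydroperoxy-6-methoxy-2-methyl-8-(2,6,6-trimethylcyclohex-1-en-1-yl)oct-2-enoate (racemic at C6)
Conditions: urea·H2O2 (4 equiv), Sc(OTf)3 (10 mol%), MeOH, 0 °C → rt
Reagents that add atoms: hydrogen peroxide (from its urea adduct), OO; methanol, CO
Why: Lewis-acid-catalysed perketalisation of a dialkyl ketone (the oxocarbenium ion formed in methanol is captured by H2O2) leaves the enoate and the tetrasubstituted alkene untouched, and the new C6 centre is left racemic because step 4 erases it.

Step 3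
Reactants: 5 methyl (2E)-6-hydroperoxy-6-methoxy-2-methyl-8-(2,6,6-trimethylcyclohex-1-en-1-yl)oct-2-enoate
Product: 6 methyl (2R)-2-{(3S)-6-methoxy-6-[2-(2,6,6-trimethylcyclohex-1-en-1-yl)ethyl]-1,2-dioxan-3-yl}propanoate (both C6 epimers)
Conditions: squaramide organocatalyst made from 9-amino-9-deoxy-epi-quinine or 9-amino-9-deoxy-epi-quinidine (whichever series gives 6) and 3,5-(CF3)2C6H3NH2 on a cyclobutenedione core (10 mol%), toluene, 0 °C → rt
Reagents that add atoms: none
Why: Proposed new method: the quinuclidine nitrogen deprotonates the hydroperoxy ketal (pKa about 12) while the squaramide NH pair binds the enoate carbonyl, so the peroxide oxygen adds 6-exo-trig through a chair to one catalyst-defined face of C3 (3S; the sense is secured by the choice between the two pseudoenantiomers), and the ester enolate, held in the A1,3-minimised conformer, is protonated by the quinuclidinium anti to the new C3–O bond (net anti addition across the E alkene), which gives 2R and the 2,3-syn relationship, both C6 epimers of 5 reacting alike; the closest known reactions are the Et2NH/CF3CH2OH intramolecular peroxy-Michael addition of hydroperoxy ketals to enoates and amine–squaramide or iminophosphorane catalysed enantioselective oxa- and sulfa-Michael additions to unsaturated esters.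

Step 4
Reactants: 6 methyl (2R)-2-{(3S)-6-methoxy-6-[2-(2,6,6-trimethylcyclohex-1-en-1-yl)ethyl]-1,2-dioxan-3-yl}propanoate
Product: 8 methyl (2R)-2-{(3S,6R)-6-methyl-6-[2-(2,6,6-trimethylcyclohex-1-en-1-yl)ethyl]-1,2-dioxan-3-yl}propanoate, via cyclic peroxycarbenium ion 7 (not isolated)
Conditions: AlMe3 (3 equiv), CH2Cl2, −78 → −20 °C
Reagents that add atoms: trimethylaluminium (AlMe3), C[Al](C)C
Why: Proposed new method: AlMe3 binds the exocyclic methoxy group and ionises either C6 epimer of 6 to the same half-chair peroxycarbenium ion 7 with the C3 side chain pseudoequatorial, and methyl is then transferred from the methoxyaluminate along the stereoelectronically preferred axial trajectory through a chair-like transition state, which puts CH3 axial and cis to the C3 substituent and the C7 chain equatorial (6R), a bias that ring closure onto a preformed CH3/CH2R centre cannot offer; the closest known reactions are the Lewis-acid-mediated allylation and silane reduction of 3-alkoxy-1,2-dioxanes and 1,2-dioxolanes through peroxycarbenium ions and the AlMe3 C-methylation of cyclic acetals, which trioxane peroxides tolerate.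

Step 5
Reactants: 8 methyl (2R)-2-{(3S,6R)-6-methyl-6-[2-(2,6,6-trimethylcyclohex-1-en-1-yl)ethyl]-1,2-dioxan-3-yl}propanoate
Product: 9 diacarperoxide C [methyl (2R)-2-[(3S,6S)-6-(4,4-dimethyl-3,8-dioxononyl)-6-methyl-1,2-dioxan-3-yl]propanoate]
Conditions: RuCl3·xH2O (5 mol%), NaIO4 (4 equiv), EtOAc/MeCN/H2O, 0 °C, 30 min
Reagents that add atoms: sodium periodate (NaIO4, oxygen source relayed by RuO4), [Na+].[O-]I(=O)(=O)=O
Why: RuO4-catalysed oxidative cleavage of the only C=C bond, an electron-rich tetrasubstituted alkene, gives the 1,6-diketone directly while the dialkyl peroxide, the ester and the three stereocentres are untouched (C6 changes from R to S only through the CIP priorities).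

**Compound list**
1 | dihydro-β-ionone, 4-(2,6,6-trimethylcyclohex-1-en-1-yl)butan-2-one | CC(=O)CCC1=C(C)CCCC1(C)C | starting material
2 | methyl (2E)-4-bromo-2-methylbut-2-enoate | COC(=O)/C(C)=C/CBr | starting material
3 | kinetic lithium enolate of 1, lithium 4-(2,6,6-trimethylcyclohex-1-en-1-yl)but-1-en-2-olate | C=C(O[Li])CCC1=C(C)CCCC1(C)C | intermediate (not isolated)
4 | methyl (2E)-2-methyl-6-oxo-8-(2,6,6-trimethylcyclohex-1-en-1-yl)oct-2-enoate | COC(=O)/C(C)=C/CCC(=O)CCC1=C(C)CCCC1(C)C | intermediate
5 | methyl (2E)-6-hydroperoxy-6-methoxy-2-methyl-8-(2,6,6-trimethylcyclohex-1-en-1-yl)oct-2-enoate (racemic) | COC(=O)/C(C)=C/CCC(OC)(OO)CCC1=C(C)CCCC1(C)C | intermediate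
6 | methyl (2R)-2-{(3S)-6-methoxy-6-[2-(2,6,6-trimethylcyclohex-1-en-1-yl)ethyl]-1,2-dioxan-3-yl}propanoate (C6 epimer mixture) | COC(=O)[C@H](C)[C@@H]1CCC(OC)(CCC2=C(C)CCCC2(C)C)OO1 | intermediate
7 | cyclic peroxycarbenium ion from 6 (C6=O1 cation, C3 and C2 as in 6) | COC(=O)[C@H](C)[C@@H]1CCC(CCC2=C(C)CCCC2(C)C)=[O+]O1 | intermediate (not isolated)
8 | methyl (2R)-2-{(3S,6R)-6-methyl-6-[2-(2,6,6-trimethylcyclohex-1-en-1-yl)ethyl]-1,2-dioxan-3-yl}propanoate | COC(=O)[C@H](C)[C@@H]1CC[C@@](C)(CCC2=C(C)CCCC2(C)C)OO1 | intermediate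
9 | diacarperoxide C, methyl (2R)-2-[(3S,6S)-6-(4,4-dimethyl-3,8-dioxononyl)-6-methyl-1,2-dioxan-3-yl]propanoate | COC(=O)[C@H](C)[C@@H]1CC[C@@](C)(CCC(=O)C(C)(C)CCCC(C)=O)OO1 | target

**Totals**
Total step count: 5. Longest linear sequence: 5 steps (1 → 4 → 5 → 6 → 8 → 9).

**Three steps most likely to fail**

Step 3 (enantioselective peroxy-Michael closure). The α-methyl enoate is a weak acceptor, the intermediate enolate can collapse to an epoxy ester by attack on the O–O bond, and neither the enantioselectivity nor the C2 protonation selectivity is precedented for this substrate. The fallback sets out from 5 and returns at 8, and replaces catalyst control by resolution. Compound 5 is cyclised with Et2NH (20 mol%) in CF3CH2OH at rt, the established racemic conditions. This gives 6 together with its mirror-image series, methyl (2S)-2-{(3R)-6-methoxy-6-[2-(2,6,6-trimethylcyclohex-1-en-1-yl)ethyl]-1,2-dioxan-3-yl}propanoate F1. The mixture is methylated as in step 4 to 8 and its enantiomer, methyl (2S)-2-{(3R,6S)-6-methyl-6-[2-(2,6,6-trimethylcyclohex-1-en-1-yl)ethyl]-1,2-dioxan-3-yl}propanoate F2, and 8 is separated from it by preparative chromatography on a chiral stationary phase.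

Step 4 (methylation of the peroxyketal). AlMe3 may ionise too slowly, may open the ring through the endocyclic oxygen, or may transfer methyl to a peroxide oxygen. The fallback sets out from 4 and returns at 8, and installs the C6 methyl group before the ring is closed.
- Wittig methylenation of 4 (Ph3PCH3Br, KOtBu, THF, 0 °C) gives methyl (2E)-2-methyl-6-methylidene-8-(2,6,6-trimethylcyclohex-1-en-1-yl)oct-2-enoate F3.
- Mukaiyama–Isayama hydroperoxysilylation of the 1,1-disubstituted alkene (Co(thd)2 cat., thd = 2,2,6,6-tetramethylheptane-3,5-dionate, O2, Et3SiH, ClCH2CH2Cl, rt) gives racemic methyl (2E)-2,6-dimethyl-6-[(triethylsilyl)peroxy]-8-(2,6,6-trimethylcyclohex-1-en-1-yl)oct-2-enoate F4.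
- HF·pyridine (THF, 0 °C) frees racemic methyl (2E)-6-hydroperoxy-2,6-dimethyl-8-(2,6,6-trimethylcyclohex-1-en-1-yl)oct-2-enoate F5.
- The appropriate pseudoenantiomer of the catalyst of step 3 closes the ring to 8 and its C6 epimer, methyl (2R)-2-{(3S,6S)-6-methyl-6-[2-(2,6,6-trimethylcyclohex-1-en-1-yl)ethyl]-1,2-dioxan-3-yl}propanoate F6, in about equal amounts because C6 is racemic; 8 is isolated by chromatography.

Step 1 (enolate alkylation with a γ-bromo enoate). Proton transfer to the product or to 2, polyalkylation, and Michael-initiated ring closure can erode the yield. The fallback sets out from 1 and returns at 4. Enolate 3 is alkylated with allyl bromide, which reacts fast at −78 °C and carries no Michael acceptor, to give 1-(2,6,6-trimethylcyclohex-1-en-1-yl)hept-6-en-3-one F7. The enoate is then made by cross-metathesis of this ketone with methyl methacrylate (second-generation Hoveyda–Grubbs catalyst, CH2Cl2, 40 °C), which gives 4 with E selectivity; the tetrasubstituted cyclohexene does not take part.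

**Further compounds**
F1 | step 3 | methyl (2S)-2-{(3R)-6-methoxy-6-[2-(2,6,6-trimethylcyclohex-1-en-1-yl)ethyl]-1,2-dioxan-3-yl}propanoate (mirror-image series of 6, both C6 epimers) | COC(=O)[C@@H](C)[C@H]1CCC(OC)(CCC2=C(C)CCCC2(C)C)OO1
F2 | step 3 | methyl (2S)-2-{(3R,6S)-6-methyl-6-[2-(2,6,6-trimethylcyclohex-1-en-1-yl)ethyl]-1,2-dioxan-3-yl}propanoate (enantiomer of 8) | COC(=O)[C@@H](C)[C@H]1CC[C@](C)(CCC2=C(C)CCCC2(C)C)OO1
F3 | step 4 | methyl (2E)-2-methyl-6-methylidene-8-(2,6,6-trimethylcyclohex-1-en-1-yl)oct-2-enoate | COC(=O)/C(C)=C/CCC(=C)CCC1=C(C)CCCC1(C)C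
F4 | step 4 | methyl (2E)-2,6-dimethyl-6-[(triethylsilyl)peroxy]-8-(2,6,6-trimethylcyclohex-1-en-1-yl)oct-2-enoate (racemic) | COC(=O)/C(C)=C/CCC(C)(OO[Si](CC)(CC)CC)CCC1=C(C)CCCC1(C)C
F5 | step 4 | methyl (2E)-6-hydroperoxy-2,6-dimethyl-8-(2,6,6-trimethylcyclohex-1-en-1-yl)oct-2-enoate (racemic) | COC(=O)/C(C)=C/CCC(C)(OO)CCC1=C(C)CCCC1(C)C
F6 | step 4 | methyl (2R)-2-{(3S,6S)-6-methyl-6-[2-(2,6,6-trimethylcyclohex-1-en-1-yl)ethyl]-1,2-dioxan-3-yl}propanoate (C6 epimer of 8) | COC(=O)[C@H](C)[C@@H]1CC[C@](C)(CCC2=C(C)CCCC2(C)C)OO1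
F7 | step 1 | 1-(2,6,6-trimethylcyclohex-1-en-1-yl)hept-6-en-3-one | C=CCCC(=O)CCC1=C(C)CCCC1(C)C
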